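Compound numbers used below are those of the steps and of the compound list that follows them.

## Analysis of the target

1. Target 31 is a flavanone: aromatic ring A (C4a to C8a) is fused to the dihydropyranone ring C (O1, C2, C3, C4), and ring B, a 2,5-dihydroxyphenyl group, sits on C2.
2. Ring A is fully differentiated: a hydroxyl on C5 hydrogen-bonded to the C4 carbonyl, a methyl ether on C7, a hydrogen on C6, and on C8 a lavandulyl chain that starts with the benzylic methylene C1'' and branches at C2'' into an isopropenyl and a prenyl arm.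
3. There are two stereocentres, C2 (S) and C2'' (R). They lie five bonds apart (C2–O1–C8a–C8–C1''–C2''), neither can steer the other, and the C2 epimers would be hard to separate, so each centre needs its own reagent control.
4. Several groups are sensitive. C2 epimerises by base-induced retro-oxa-Michael opening to the chalcone. The hydroquinone of ring B is oxidised by air. The 1,5-diene of the side chain is open to acid-induced hydration and cation cyclisation. C2'' would be lost if a carbonyl precursor of the isopropenyl group enolised.
5. The main difficulty is ring A: a phloroglucinol core whose three oxygens must end in three different states and whose C8 must carry a chiral, branched alkyl group that no direct C-alkylation delivers regio- or stereoselectively.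
6. The strategy rests on the fact that C1'' is a benzylic CH2 on C8, next to C8a–O1. The atoms C1''–C8–C8a–O8a are therefore the skeleton of an ortho-quinone methide; an enolate that adds to C1'' becomes C2'', and its acyl carbon is caught by O8a.
7. The lactone formed in this way creates C2'' and at the same time marks O8a as different from O5, which later lets ring C be attached at C4a without ambiguity.

## Retrosynthetic reasoning

**31 ⇒ 30.** The last operation is cleavage of the three methoxymethyl ethers on O5, O2' and O5'. Keeping the hydroquinone and the chelated O5 phenol masked until the end protects ring B from oxidation and keeps acidic protons out of the organometallic and hydride steps. The forward step must remove three acetals without protonating the two side-chain alkenes and without opening ring C.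

**30 ⇒ 28 (via 29).** The C2–H bond is cut, leading back to flavone 28. Because C2 cannot be controlled by the distant C2'', it is best created on a flat precursor by a chiral catalyst, and a flavone has no ring C stereocentre to lose while ring C is assembled. The forward step is an enantioface-selective conjugate delivery of hydride to C2 that leaves both side-chain alkenes alone. The C4 carbonyl is parked as silyl enol ether 29 until work-up.

**28 ⇒ 26 ⇒ 25 ⇒ 23 + 15.** Ring C is opened at O1–C2 to give the ortho-hydroxyaryl ynone 26. The ynone is taken back to propargylic alcohol 25, and this is cut at C3–C4 into salicylaldehyde 23 and ring B alkyne 15, used as its acetylide 24. C3–C4 is preferred to C2–C1' because it joins two fragments of similar size by a plain carbonyl addition. Closure through the amine adduct 27 can only occur at C2, so the six-membered ring is secured over the five-membered alternative.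

**23 ⇒ 22.** The C4a–C4 bond is cut. In phenol 22 the only free position ortho to the O8a hydroxyl is C4a, so a phenoxide-templated ortho-formylation is regiochemically unambiguous. C6 is para to O8a and is not reached. This is where the O8a/O5 distinction made in the key step is used.

**22 ⇒ 21 ⇒ 20 ⇒ 19 ⇒ 18 ⇒ 17.** The isopropenyl group is traced back to the lactone carbonyl: the C=CH2 bond is cut (ketone 20), then the C–CH3 bond (Weinreb amide 19), and the amide is the ring-opened form of lactone 17. The phenol released on opening (18) is silylated (19) so that the methyl addition and the methylenation run without an acidic OH or a cyclic hemiketal, and it is unmasked again in 22. Since C2'' is alpha to the carbonyl in 20, the methylenation must be non-basic.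

**17 ⇒ 12 + 7 (via 16).** The key disconnection cuts C1''–C2'' and the O8a–acyl bond. It is made here because it is the only place where the side-chain carbon, the stereocentre and the oxygen label can be installed in one operation from two achiral, simple partners. Fluoride turns 12 into methide 16, and a chiral carbene turns 7 into an enolate. The forward reaction must join them with control of the enolate face and without epimerising the product at C3.

**12 ⇒ 11 ⇒ 10 ⇒ 9 ⇒ 8.** The bromide is taken back to benzylic alcohol 11, aldehyde 10 and the commercial dihydroxybenzaldehyde 8. The two phenols of 8 differ intrinsically: the para hydroxyl is free, the ortho one is chelated to the aldehyde. O5 can therefore receive the fluoride-stable acetal first and O8a the fluoride-labile silyl group second.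

**7 ⇒ 5 + 6; 5 ⇒ 4 ⇒ 1 + 2 (via 3).** The acyl imidazole comes from acid 5 and 6. The acid is cut at C2–C3 by a [3,3] shift of ketene acetal 3, which builds the trisubstituted alkene of the future prenyl arm from 1 and 2.

**15 ⇒ 14 ⇒ 13.** The alkyne is taken back by one-carbon homologation to aldehyde 14, which is the bis-acetal of commercial 13.

## Alternatives that were turned down

**Alternative 1:** Ring A would be built last. The disconnection cuts C4a–C5 and C8–C8a. Ring B, ring C and C2 arrive in the (2S)-5-bromo-2-aryl-2,3-dihydropyran-4-one A2, and C5–C8 with the side chain arrive in the 1,3-dimethoxy-1-silyloxydiene A3. A (4+2) cycloaddition, then loss of HBr and of the silyl methyl acetal unit, would give flavanone A1.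
- For: it is the most convergent plan. The polarity of the two partners fixes the regiochemistry. The O5 (free)/O7 (methyl) distinction comes for nothing, and A1 is one deprotection from 31. On step count it is clearly stronger than the chosen route.
- Against: the reacting double bond of A2 belongs to a vinylogous ester whose beta carbon carries O1, so it is an electron-rich, reluctant dienophile that bromine only partly activates. A3 must react through a terminus bearing a branched substituent, and its ketene acetal end is hydrolytically fragile. The aromatisation needs base or heat on an intermediate in which O1 is beta to a ketone; ring C can then open and C2 can scramble. A3 must also be made from an enantiopure lavandulyl unit, so the key step does nothing for C2''.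
- Comparison: the chosen route is longer, but it creates C2'' catalytically from achiral material and puts no stress on C2, which is made at the penultimate step.

**Alternative 2:** Ring A would be made by benzannulation. C8–C8a and C6–C7 are cut (C4a–C8a is re-formed in the final electrocyclisation). Thermolysis of 3-(methoxymethoxy)cyclobutenone A5 with the lavandulyl methoxyalkyne A6 would give phenol A4, which is identical with 22 of the chosen route.
- For: a reagent-free thermal cascade (4π opening, ketene–alkyne (2+2), 4π opening, 6π closure) fixes the whole substitution pattern by mechanism and leaves only O8a free. It reaches the very intermediate 22 in one step where the chosen route needs twelve linear steps. On step economy to this point it is stronger.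
- Against: the cascade does not create C2''. A6 must carry the stereocentre, so an enantiopure lavandulyl unit has to be bought or made and then homologated to a 1-methoxyalkyne, a labile class. A5 is a hydrolytically sensitive 3-alkoxycyclobutenone whose donor-substituted vinylketene can dimerise. The intermediate ketenes have the isopropenyl and prenyl alkenes within reach for intramolecular (2+2) capture.
- Comparison: the chosen route gives up the brevity. In exchange it makes C2'' in the same catalytic step that attaches the chain to ring A, from stable and inexpensive precursors.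

**Alternative 3:** Ring C would be closed by carbene C–H insertion. C2–C3 is cut; diazomethyl ketone A8, with a 2,5-disilyloxybenzyl ether on O8a, would lose N2 on a chiral dirhodium tetracarboxylate (divalent rhodium). The carbene at C3 would insert into one benzylic C–H bond to give flavanone A7.
- For: ring closure and C2 are achieved together from an achiral CH2, at a late stage. The all-silyl protection of A7 allows a final fluoride deprotection, which is kinder to the side-chain alkenes than the acid used at the end of the chosen route. On that point it is stronger.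
- Against: an acceptor-only carbene from a diazomethyl ketone is the least selective carbene class, and 1,6-insertion with useful enantiocontrol is uncertain. The carbene has easier outlets: oxonium ylide formation at O1 with a benzyl shift, cyclopropanation of the isopropenyl or prenyl alkene, and addition to electron-rich ring B. A8 needs a diazoketone built on a doubly ortho-substituted benzoic acid. The plan also says nothing about ring A or C2''.
- Comparison: the chosen route sets C2 by a conjugate reduction that has a clean fallback, and it solves the ring A and C2'' problems that this alternative leaves open.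

Key step: step 10

Assumption: the hands of the two chiral catalysts written in steps 10 and 20 are those expected by analogy with related substrates; both exist in either hand, and the other hand is taken if a trial on a model compound shows the opposite sense of induction.

## Route

Step 1
Reactants: 1 2-methylbut-3-en-2-ol; 2 triethyl orthoacetate
Product: 4 ethyl 5-methylhex-4-enoate, via ketene acetal 3 (not isolated)
Conditions: EtCO2H (cat.), neat, 140 °C, EtOH distilled off
Reagents that add atoms: none
Why: Johnson–Claisen rearrangement: acid-catalysed exchange gives ketene acetal 3, whose [3,3]-sigmatropic shift forms the new C–C bond at the vinyl terminus and leaves the trisubstituted alkene of the future prenyl arm.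

Step 2
Reactants: 4 ethyl 5-methylhex-4-enoate
Product: 5 5-methylhex-4-enoic acid
Conditions: LiOH·H2O, THF/MeOH/H2O, rt; then 1 M HCl to pH 3
Reagents that add atoms: lithium hydroxide, [Li+].[OH-]
Why: Plain ester saponification by acyl–oxygen cleavage; the isolated trisubstituted alkene is inert to hydroxide and to the brief cold acidification.

Step 3
Reactants: 5 5-methylhex-4-enoic acid; 6 1,1'-carbonyldiimidazole
Product: 7 1-(1H-imidazol-1-yl)-5-methylhex-4-en-1-one
Conditions: CH2Cl2, rt, until gas evolution stops; quick cold water wash, dried, used within a day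
Reagents that add atoms: none
Why: Carboxyl activation with carbonyldiimidazole, driven by loss of CO2; aliphatic acyl imidazoles survive a short aqueous wash and are the acyl donors required by the carbene step.

Step 4
Reactants: 8 2,4-dihydroxy-6-methoxybenzaldehyde
Product: 9 2-hydroxy-6-methoxy-4-(methoxymethoxy)benzaldehyde
Conditions: MOMCl (1.05 equiv), i-Pr2NEt, CH2Cl2, 0 °C
Reagents that add atoms: chloro(methoxy)methane, COCCl
Why: Selective O-alkylation: the 4-hydroxyl (the future O5) is the more acidic and unchelated phenol, whereas the 2-hydroxyl is tied up in a hydrogen bond to the aldehyde, so one equivalent of reagent should protect only the 4-position.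

Step 5
Reactants: 9 2-hydroxy-6-methoxy-4-(methoxymethoxy)benzaldehyde
Product: 10 2-[(tert-butyldimethylsilyl)oxy]-6-methoxy-4-(methoxymethoxy)benzaldehyde
Conditions: TBSCl, imidazole, DMF, rt
Reagents that add atoms: tert-butyl(chloro)dimethylsilane, CC(C)(C)[Si](C)(C)Cl
Why: Imidazole-promoted silylation of the remaining chelated phenol (the future O8a); this places the fluoride-labile trigger on the oxygen that will become the methide oxygen.

Step 6
Reactants: 10 2-[(tert-butyldimethylsilyl)oxy]-6-methoxy-4-(methoxymethoxy)benzaldehyde
Product: 11 {2-[(tert-butyldimethylsilyl)oxy]-6-methoxy-4-(methoxymethoxy)phenyl}methanol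
Conditions: NaBH4, THF/MeOH (10:1), −10 °C, short time; pH 7 buffer
Reagents that add atoms: none
Why: Borohydride reduction of the aldehyde; low temperature, little methanol and a buffered quench are chosen to suppress migration of the silyl group from the phenol oxygen to the new benzylic alkoxide.

Step 7
Reactants: 11 {2-[(tert-butyldimethylsilyl)oxy]-6-methoxy-4-(methoxymethoxy)phenyl}methanol
Product: 12 tert-butyl[2-(bromomethyl)-3-methoxy-5-(methoxymethoxy)phenoxy]dimethylsilane
Conditions: CBr4 (1.3 equiv), PPh3 (1.25 equiv, added last in portions), 2,6-lutidine (0.5 equiv), CH2Cl2, −20 → 0 °C; pentane, rapid filtration through basic Al2O3; used at once as a cold solution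
Reagents that add atoms: carbon tetrabromide, BrC(Br)(Br)Br
Why: Appel bromination under essentially neutral conditions, so the acetal and the silyl ether see no HBr; the bromide of this trioxygenated ring ionises easily, so it is not chromatographed or stored but taken directly into step 10.

Step 8
Reactants: 13 2,5-dihydroxybenzaldehyde
Product: 14 2,5-bis(methoxymethoxy)benzaldehyde
Conditions: MOMCl (3 equiv), i-Pr2NEt (4 equiv), DMAP (cat.), CH2Cl2, 0 → 40 °C, Ar
Reagents that add atoms: chloro(methoxy)methane, COCCl
Why: Exhaustive O-alkylation of both phenols; excess reagent and gentle heating overcome the chelation of the 2-hydroxyl, and the acetals match the O5 protecting group so that one final operation removes all three.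

Step 9
Reactants: 14 2,5-bis(methoxymethoxy)benzaldehyde
Product: 15 2-ethynyl-1,4-bis(methoxymethoxy)benzene
Conditions: MeC(O)C(N2)P(O)(OMe)2, K2CO3, MeOH, 0 °C → rt
Reagents that add atoms: dimethyl (1-diazo-2-oxopropyl)phosphonate, CC(=O)C(=[N+]=[N-])P(=O)(OC)OC
Why: Seyferth–Gilbert homologation in the Ohira–Bestmann form: methanolysis releases the diazomethylphosphonate anion, which converts the aldehyde into the terminal alkyne under mild carbonate conditions that the aryl acetals tolerate.

Step 10
Reactants: 12 tert-butyl[2-(bromomethyl)-3-methoxy-5-(methoxymethoxy)phenoxy]dimethylsilane; 7 1-(1H-imidazol-1-yl)-5-methylhex-4-en-1-one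
Product: 17 (3R)-5-methoxy-7-(methoxymethoxy)-3-(3-methylbut-2-en-1-yl)chroman-2-one, via ortho-quinone methide 16 (not isolated)
Conditions: (5aS,10bR)-2-(2,4,6-trimethylphenyl)-5a,10b-dihydro-4H,6H-indeno[2,1-b][1,2,4]triazolo[4,3-d][1,4]oxazin-2-ium tetrafluoroborate (15 mol%), CsF (2.2 equiv), 18-crown-6 (2.2 equiv), 4 Å MS, THF, −20 °C → rt
Reagents that add atoms: none
Why: Fluoride cleaves the aryl silyl ether of 12 and the phenoxide expels bromide by 1,4-elimination to give ortho-quinone methide 16, while the carbene freed from the triazolium salt adds to acyl imidazole 7, displaces the azole and, after loss of the alpha proton to the liberated azolide, becomes a chiral azolium enolate. The enolate carbon (the future C2'') adds to the exocyclic methide carbon (C1'') of 16, which restores the aromatic ring, and the phenoxide O8a then attacks the acyl azolium carbonyl in a 6-exo-trig lactonisation that closes the chroman-2-one ring and returns the carbene. The closest known reaction type is the carbene-catalysed formal (4+2) annulation of acyl-imidazole-derived azolium enolates with fluoride-generated ortho-quinone methides to 3-substituted dihydrocoumarins, applied here to a more electron-rich methide. The only new stereocentre, C3 of the lactone (C2''), is set by the catalyst: the fused indane of the aminoindanol backbone shields one face of the enolate so that 16 approaches the other, which should give the 3R lactone with the hand of catalyst shown. Regioselectivity needs no control, because 16 can form only across C1''–C8–C8a–O8a and has a single electrophilic terminus; the methide carbon is unsubstituted, so no second stereocentre arises. The step does need the catalysed pathway to outrun self-condensation of 16 and its capture by the azole, which is why sparingly soluble CsF with 18-crown-6 releases 16 slowly into an excess of enolate, and it needs the product not to epimerise at C3, which is why the temperature is kept low and the reaction is stopped once 12 is consumed.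

Step 11
Reactants: 17 (3R)-5-methoxy-7-(methoxymethoxy)-3-(3-methylbut-2-en-1-yl)chroman-2-one
Product: 18 (2R)-2-{[2-hydroxy-6-methoxy-4-(methoxymethoxy)phenyl]methyl}-N-methoxy-N,5-dimethylhex-4-enamide
Conditions: Me(MeO)NH·HCl, AlMe3, CH2Cl2, 0 °C → rt; aq. potassium sodium tartrate
Reagents that add atoms: N,O-dimethylhydroxylamine hydrochloride, CNOC.Cl
Why: Weinreb aminolysis of an activated aryl ester by the aluminium amide; the reagent is weakly basic, so the alpha stereocentre should survive, and ring opening releases O8a as the only free phenol.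

Step 12
Reactants: 18 (2R)-2-{[2-hydroxy-6-methoxy-4-(methoxymethoxy)phenyl]methyl}-N-methoxy-N,5-dimethylhex-4-enamide
Product: 19 (2R)-2-({2-[(tert-butyldimethylsilyl)oxy]-6-methoxy-4-(methoxymethoxy)phenyl}methyl)-N-methoxy-N,5-dimethylhex-4-enamide
Conditions: TBSCl, imidazole, DMF, rt (directly after step 11)
Reagents that add atoms: tert-butyl(chloro)dimethylsilane, CC(C)(C)[Si](C)(C)Cl
Why: Phenol silylation; it prevents relactonisation of 18, removes the acidic proton before the Grignard and titanium steps, and prevents the later ketone from closing to a cyclic hemiketal.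

Step 13
Reactants: 19 (2R)-2-({2-[(tert-butyldimethylsilyl)oxy]-6-methoxy-4-(methoxymethoxy)phenyl}methyl)-N-methoxy-N,5-dimethylhex-4-enamide
Product: 20 (3R)-3-({2-[(tert-butyldimethylsilyl)oxy]-6-methoxy-4-(methoxymethoxy)phenyl}methyl)-6-methylhept-5-en-2-one
Conditions: MeMgBr, THF, −20 → 0 °C; cold aq. NH4Cl
Reagents that add atoms: methylmagnesium bromide, C[Mg]Br
Why: Weinreb ketone synthesis: the chelated tetrahedral adduct stops the addition at the ketone stage and releases the ketone only on quench, so the alpha centre is not exposed to base as a ketone.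

Step 14
Reactants: 20 (3R)-3-({2-[(tert-butyldimethylsilyl)oxy]-6-methoxy-4-(methoxymethoxy)phenyl}methyl)-6-methylhept-5-en-2-one
Product: 21 tert-butyl{3-methoxy-5-(methoxymethoxy)-2-[(2R)-5-methyl-2-(prop-1-en-2-yl)hex-4-en-1-yl]phenoxy}dimethylsilane
Conditions: Cp2TiMe2 (3 equiv), toluene/THF, 65 °C, dark
Reagents that add atoms: dimethyltitanocene, [CH3-].[CH3-].[Ti+4].c1cc[cH-]c1.c1cc[cH-]c1
Why: Petasis methylenation: thermally generated Cp2Ti=CH2 converts the ketone into the isopropenyl group through an oxatitanacyclobutane; the reagent is non-basic, so the enolisable alpha centre (C2'') should keep its configuration, and the trisubstituted alkene, acetal and silyl ether are inert.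

Step 15
Reactants: 21 tert-butyl{3-methoxy-5-(methoxymethoxy)-2-[(2R)-5-methyl-2-(prop-1-en-2-yl)hex-4-en-1-yl]phenoxy}dimethylsilane
Product: 22 3-methoxy-5-(methoxymethoxy)-2-[(2R)-5-methyl-2-(prop-1-en-2-yl)hex-4-en-1-yl]phenol
Conditions: Bu4NF, THF, 0 °C
Reagents that add atoms: none
Why: Fluoride desilylation of an aryl silyl ether; the conditions are basic rather than acidic, which matters because the free O8a phenol and the isopropenyl group would cyclise to a chroman under acid.

Step 16
Reactants: 22 3-methoxy-5-(methoxymethoxy)-2-[(2R)-5-methyl-2-(prop-1-en-2-yl)hex-4-en-1-yl]phenol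
Product: 23 2-hydroxy-4-methoxy-6-(methoxymethoxy)-3-[(2R)-5-methyl-2-(prop-1-en-2-yl)hex-4-en-1-yl]benzaldehyde
Conditions: MgCl2 (anhydrous), Et3N, (CH2O)n, MeCN, 80 °C
Reagents that add atoms: formaldehyde (as paraformaldehyde), C=O
Why: Casiraghi–Skattebøl ortho-formylation: the magnesium phenoxide delivers formaldehyde to the ortho carbon and a second formaldehyde oxidises the hydroxymethyl group by hydride transfer; C4a is the only free ortho position of the O8a phenol, so the regiochemistry is fixed, and the amine-buffered medium should spare the acetal and the alkenes.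

Step 17
Reactants: 23 2-hydroxy-4-methoxy-6-(methoxymethoxy)-3-[(2R)-5-methyl-2-(prop-1-en-2-yl)hex-4-en-1-yl]benzaldehyde; 15 2-ethynyl-1,4-bis(methoxymethoxy)benzene
Product: 25 3-[2,5-bis(methoxymethoxy)phenyl]-1-{2-hydroxy-4-methoxy-6-(methoxymethoxy)-3-[(2R)-5-methyl-2-(prop-1-en-2-yl)hex-4-en-1-yl]phenyl}prop-2-yn-1-ol (both carbinol epimers), via lithium acetylide 24 (not isolated)
Conditions: 15 (2.5 equiv), n-BuLi (2.4 equiv), THF, −78 °C; then 23, −78 → −20 °C; cold pH 7 buffer; crude product taken on
Reagents that add atoms: none
Why: Acetylide addition to an aldehyde: the first equivalent of 24 deprotonates the phenol and the lithium phenoxide chelates and activates the neighbouring carbonyl for the second; the new carbinol centre is irrelevant because it is oxidised in the next step.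

Step 18
Reactants: 25 3-[2,5-bis(methoxymethoxy)phenyl]-1-{2-hydroxy-4-methoxy-6-(methoxymethoxy)-3-[(2R)-5-methyl-2-(prop-1-en-2-yl)hex-4-en-1-yl]phenyl}prop-2-yn-1-ol
Product: 26 3-[2,5-bis(methoxymethoxy)phenyl]-1-{2-hydroxy-4-methoxy-6-(methoxymethoxy)-3-[(2R)-5-methyl-2-(prop-1-en-2-yl)hex-4-en-1-yl]phenyl}prop-2-yn-1-one
Conditions: activated MnO2 (excess), CH2Cl2, rt
Reagents that add atoms: none
Why: Manganese dioxide oxidation of a doubly activated (benzylic and propargylic) alcohol; the neutral heterogeneous oxidant leaves the unactivated alkenes and acetals alone, and the ynone is stabilised by the hydrogen bond from O8a–H.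

Step 19
Reactants: 26 3-[2,5-bis(methoxymethoxy)phenyl]-1-{2-hydroxy-4-methoxy-6-(methoxymethoxy)-3-[(2R)-5-methyl-2-(prop-1-en-2-yl)hex-4-en-1-yl]phenyl}prop-2-yn-1-one
Product: 28 2-[2,5-bis(methoxymethoxy)phenyl]-7-methoxy-5-(methoxymethoxy)-8-[(2R)-5-methyl-2-(prop-1-en-2-yl)hex-4-en-1-yl]-4H-chromen-4-one, via enaminone 27 (not isolated)
Conditions: Et2NH, EtOH, rt → 60 °C
Reagents that add atoms: none
Why: Amine-mediated chromone closure: conjugate addition of the secondary amine to the ynone gives enaminone 27, and the phenol O8a then displaces the amine at the same carbon by addition–elimination; because the oxygen must attack the amine-bearing carbon (C2), the six-membered flavone is formed and the five-membered aurone is excluded.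

Step 20
Reactants: 28 2-[2,5-bis(methoxymethoxy)phenyl]-7-methoxy-5-(methoxymethoxy)-8-[(2R)-5-methyl-2-(prop-1-en-2-yl)hex-4-en-1-yl]-4H-chromen-4-one
Product: 30 (2S)-2-[2,5-bis(methoxymethoxy)phenyl]-7-methoxy-5-(methoxymethoxy)-8-[(2R)-5-methyl-2-(prop-1-en-2-yl)hex-4-en-1-yl]-2,3-dihydro-4H-chromen-4-one, via silyl enol ether 29 (not isolated)
Conditions: Cu(OAc)2 (5 mol%), (S)-DTBM-SEGPHOS (5.5 mol%), (EtO)2MeSiH (3 equiv), toluene, no alcohol additive, 0 °C → rt; then aq. NH4F, MeOH, 0 °C
Reagents that add atoms: none
Why: Asymmetric conjugate reduction by a phosphine-ligated copper hydride (monovalent copper) formed from Cu(OAc)2 and the silane: hydride adds to C2 of the chromone enone, the copper enolate is silylated to 29 (which turns the catalyst over and shields C4 from 1,2-reduction), and buffered fluoride releases the ketone without base. C2 is set by the chiral bisphosphine alone, which should deliver hydride to the face that gives 2S, while the unactivated isopropenyl and prenyl alkenes react far more slowly with copper hydride than the enone.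

Step 21
Reactants: 30 (2S)-2-[2,5-bis(methoxymethoxy)phenyl]-7-methoxy-5-(methoxymethoxy)-8-[(2R)-5-methyl-2-(prop-1-en-2-yl)hex-4-en-1-yl]-2,3-dihydro-4H-chromen-4-one
Product: 31 (2S)-2-(2,5-dihydroxyphenyl)-5-hydroxy-7-methoxy-8-[(2R)-5-methyl-2-(prop-1-en-2-yl)hex-4-en-1-yl]-2,3-dihydro-4H-chromen-4-one
Conditions: HCl (1.25 M in MeOH), degassed, 0 °C → rt, Ar; NaHCO3 quench
Reagents that add atoms: none
Why: Acid-catalysed acetal exchange transfers the three methoxymethyl groups to methanol; no phenol lies ortho to the side chain (O7 is methylated, O8a is in ring C), so the usual acid cyclisation of prenylated phenols has no partner, C2 is not labile under acid, and dilute anhydrous acid at low temperature should leave the two alkenes unprotonated.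

## Compound list

1 | 2-methylbut-3-en-2-ol | C=CC(C)(C)O | starting material
2 | triethyl orthoacetate | CC(OCC)(OCC)OCC | starting material
3 | 3-[(1-ethoxyethenyl)oxy]-3-methylbut-1-ene (ketene acetal, not isolated) | C=C(OCC)OC(C)(C)C=C | intermediate
4 | ethyl 5-methylhex-4-enoate | CCOC(=O)CCC=C(C)C | intermediate
5 | 5-methylhex-4-enoic acid | CC(C)=CCCC(=O)O | intermediate
6 | 1,1'-carbonyldiimidazole | O=C(n1ccnc1)n1ccnc1 | starting material
7 | 1-(1H-imidazol-1-yl)-5-methylhex-4-en-1-one | CC(C)=CCCC(=O)n1ccnc1 | intermediate
8 | 2,4-dihydroxy-6-methoxybenzaldehyde | O=Cc1c(O)cc(O)cc1OC | starting material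
9 | 2-hydroxy-6-methoxy-4-(methoxymethoxy)benzaldehyde | O=Cc1c(O)cc(OCOC)cc1OC | intermediate
10 | 2-[(tert-butyldimethylsilyl)oxy]-6-methoxy-4-(methoxymethoxy)benzaldehyde | O=Cc1c(OC)cc(OCOC)cc1O[Si](C)(C)C(C)(C)C | intermediate
11 | {2-[(tert-butyldimethylsilyl)oxy]-6-methoxy-4-(methoxymethoxy)phenyl}methanol | OCc1c(OC)cc(OCOC)cc1O[Si](C)(C)C(C)(C)C | intermediate
12 | tert-butyl[2-(bromomethyl)-3-methoxy-5-(methoxymethoxy)phenoxy]dimethylsilane | BrCc1c(OC)cc(OCOC)cc1O[Si](C)(C)C(C)(C)C | intermediate
13 | 2,5-dihydroxybenzaldehyde | O=Cc1cc(O)ccc1O | starting material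
14 | 2,5-bis(methoxymethoxy)benzaldehyde | O=Cc1cc(OCOC)ccc1OCOC | intermediate
15 | 2-ethynyl-1,4-bis(methoxymethoxy)benzene | C#Cc1cc(OCOC)ccc1OCOC | intermediate
16 | 5-methoxy-3-(methoxymethoxy)-6-methylidenecyclohexa-2,4-dien-1-one (ortho-quinone methide, not isolated) | C=C1C(OC)=CC(OCOC)=CC1=O | intermediate
17 | (3R)-5-methoxy-7-(methoxymethoxy)-3-(3-methylbut-2-en-1-yl)chroman-2-one | O=C1[C@H](CC=C(C)C)Cc2c(OC)cc(OCOC)cc2O1 | intermediate
18 | (2R)-2-{[2-hydroxy-6-methoxy-4-(methoxymethoxy)phenyl]methyl}-N-methoxy-N,5-dimethylhex-4-enamide | CON(C)C(=O)[C@H](CC=C(C)C)Cc1c(OC)cc(OCOC)cc1O | intermediate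
19 | (2R)-2-({2-[(tert-butyldimethylsilyl)oxy]-6-methoxy-4-(methoxymethoxy)phenyl}methyl)-N-methoxy-N,5-dimethylhex-4-enamide | CON(C)C(=O)[C@H](CC=C(C)C)Cc1c(OC)cc(OCOC)cc1O[Si](C)(C)C(C)(C)C | intermediate
20 | (3R)-3-({2-[(tert-butyldimethylsilyl)oxy]-6-methoxy-4-(methoxymethoxy)phenyl}methyl)-6-methylhept-5-en-2-one | CC(=O)[C@H](CC=C(C)C)Cc1c(OC)cc(OCOC)cc1O[Si](C)(C)C(C)(C)C | intermediate
21 | tert-butyl{3-methoxy-5-(methoxymethoxy)-2-[(2R)-5-methyl-2-(prop-1-en-2-yl)hex-4-en-1-yl]phenoxy}dimethylsilane | C=C(C)[C@H](CC=C(C)C)Cc1c(OC)cc(OCOC)cc1O[Si](C)(C)C(C)(C)C | intermediate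
22 | 3-methoxy-5-(methoxymethoxy)-2-[(2R)-5-methyl-2-(prop-1-en-2-yl)hex-4-en-1-yl]phenol | C=C(C)[C@H](CC=C(C)C)Cc1c(OC)cc(OCOC)cc1O | intermediate
23 | 2-hydroxy-4-methoxy-6-(methoxymethoxy)-3-[(2R)-5-methyl-2-(prop-1-en-2-yl)hex-4-en-1-yl]benzaldehyde | C=C(C)[C@H](CC=C(C)C)Cc1c(OC)cc(OCOC)c(C=O)c1O | intermediate
24 | lithium [2,5-bis(methoxymethoxy)phenyl]acetylide (not isolated) | [Li]C#Cc1cc(OCOC)ccc1OCOC | intermediate
25 | 3-[2,5-bis(methoxymethoxy)phenyl]-1-{2-hydroxy-4-methoxy-6-(methoxymethoxy)-3-[(2R)-5-methyl-2-(prop-1-en-2-yl)hex-4-en-1-yl]phenyl}prop-2-yn-1-ol (both carbinol epimers) | C=C(C)[C@H](CC=C(C)C)Cc1c(OC)cc(OCOC)c(C(O)C#Cc2cc(OCOC)ccc2OCOC)c1O | intermediate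
26 | 3-[2,5-bis(methoxymethoxy)phenyl]-1-{2-hydroxy-4-methoxy-6-(methoxymethoxy)-3-[(2R)-5-methyl-2-(prop-1-en-2-yl)hex-4-en-1-yl]phenyl}prop-2-yn-1-one | C=C(C)[C@H](CC=C(C)C)Cc1c(OC)cc(OCOC)c(C(=O)C#Cc2cc(OCOC)ccc2OCOC)c1O | intermediate
27 | 3-[2,5-bis(methoxymethoxy)phenyl]-3-(diethylamino)-1-{2-hydroxy-4-methoxy-6-(methoxymethoxy)-3-[(2R)-5-methyl-2-(prop-1-en-2-yl)hex-4-en-1-yl]phenyl}prop-2-en-1-one (enaminone, not isolated) | C=C(C)[C@H](CC=C(C)C)Cc1c(OC)cc(OCOC)c(C(=O)C=C(N(CC)CC)c2cc(OCOC)ccc2OCOC)c1O | intermediate
28 | 2-[2,5-bis(methoxymethoxy)phenyl]-7-methoxy-5-(methoxymethoxy)-8-[(2R)-5-methyl-2-(prop-1-en-2-yl)hex-4-en-1-yl]-4H-chromen-4-one | C=C(C)[C@H](CC=C(C)C)Cc1c(OC)cc(OCOC)c2c1OC(c1cc(OCOC)ccc1OCOC)=CC2=O | intermediate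
29 | (2S)-2-[2,5-bis(methoxymethoxy)phenyl]-4-{[diethoxy(methyl)silyl]oxy}-7-methoxy-5-(methoxymethoxy)-8-[(2R)-5-methyl-2-(prop-1-en-2-yl)hex-4-en-1-yl]-2H-chromene (silyl enol ether, not isolated) | C=C(C)[C@H](CC=C(C)C)Cc1c(OC)cc(OCOC)c2c1O[C@H](c1cc(OCOC)ccc1OCOC)C=C2O[Si](C)(OCC)OCC | intermediate
30 | (2S)-2-[2,5-bis(methoxymethoxy)phenyl]-7-methoxy-5-(methoxymethoxy)-8-[(2R)-5-methyl-2-(prop-1-en-2-yl)hex-4-en-1-yl]-2,3-dihydro-4H-chromen-4-one | C=C(C)[C@H](CC=C(C)C)Cc1c(OC)cc(OCOC)c2c1O[C@H](c1cc(OCOC)ccc1OCOC)CC2=O | intermediate
31 | (2S)-2-(2,5-dihydroxyphenyl)-5-hydroxy-7-methoxy-8-[(2R)-5-methyl-2-(prop-1-en-2-yl)hex-4-en-1-yl]-2,3-dihydro-4H-chromen-4-one | C=C(C)[C@H](CC=C(C)C)Cc1c(OC)cc(O)c2c1O[C@H](c1cc(O)ccc1O)CC2=O | target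

## Step count and least certain steps

Total step count: 21. Longest linear sequence: 16 steps (steps 4–7 and 10–21, from 8). The side branches are steps 1–3 (to 7) and steps 8–9 (to 15).

**Step 10 (key step).**
- What may go wrong: the catalysed pathway may lose out to self-condensation of the electron-rich, less electrophilic methide or to its capture by the azole. The enantiomeric purity may also erode, either through an uncatalysed enolate pathway or through reversible opening of the aryl ester product by the carbene followed by re-enolisation.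
- Fallback: the stereocentre would be set by an auxiliary instead of a catalyst. Acid 5, activated as its pivaloyl mixed anhydride, would acylate lithiated (4S)-4-benzyl-1,3-oxazolidin-2-one to give (4S)-4-benzyl-3-(5-methylhex-4-enoyl)-1,3-oxazolidin-2-one F1. Its sodium enolate (NaN(SiMe3)2, THF, −78 °C) would be alkylated by bromide 12 on the face away from the benzyl group to give (4S)-4-benzyl-3-[(2R)-2-({2-[(tert-butyldimethylsilyl)oxy]-6-methoxy-4-(methoxymethoxy)phenyl}methyl)-5-methylhex-4-enoyl]-1,3-oxazolidin-2-one F2. Transamination with the aluminium amide of step 11 would cleave the auxiliary and give Weinreb amide 19, where the route is rejoined.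

**Step 20.**
- What may go wrong: hydride delivery to C2 may be slow, because this carbon is flanked by a twisted, ortho-substituted ring B. Facial selectivity may be poor, which would give C2 epimers that differ only at a centre remote from C2'' and are unlikely to separate. Over-reduction at C4 is possible if the silyl enol ether is hydrolysed in the flask.
- Fallback: resolution instead of induction. Flavone 28 would be reduced with an achiral, less hindered copper hydride (Cu(OAc)2, 1,2-bis(diphenylphosphino)benzene, (EtO)2MeSiH) to the C2-epimeric mixture (2RS)-2-[2,5-bis(methoxymethoxy)phenyl]-7-methoxy-5-(methoxymethoxy)-8-[(2R)-5-methyl-2-(prop-1-en-2-yl)hex-4-en-1-yl]-2,3-dihydro-4H-chromen-4-one F3. Asymmetric transfer hydrogenation ([Cp*RhCl2]2, TsDPEN in the hand that consumes the 2R epimer, expected to be R,R; HCO2H/Et3N) would reduce that epimer to the cis alcohol (2R,4R)-2-[2,5-bis(methoxymethoxy)phenyl]-7-methoxy-5-(methoxymethoxy)-8-[(2R)-5-methyl-2-(prop-1-en-2-yl)hex-4-en-1-yl]-3,4-dihydro-2H-chromen-4-ol F4. The unreacted 2S epimer is 30, separable from the alcohol by chromatography.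

**Step 7.**
- What may go wrong: the benzylic bromide may ionise, and the cation may alkylate the electron-rich ring of another molecule. It may also quaternise the phosphine before it reaches step 10.
- Fallback: a stable leaving group would be used. Alcohol 11 would be acetylated (Ac2O, Et3N, DMAP) to {2-[(tert-butyldimethylsilyl)oxy]-6-methoxy-4-(methoxymethoxy)phenyl}methyl acetate F5, which can be purified and stored. Under the conditions of step 10, fluoride desilylation and 1,4-elimination of acetate, which is facile on this electron-rich ring, would give the same methide 16 and hence lactone 17.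

**Step 17.**
- What may go wrong: addition to an aldehyde deactivated by the neighbouring phenoxide and flanked by two ortho substituents may be incomplete. The product carbinol may ionise to an alkynyl quinone methide on work-up or on silica.
- Fallback: the phenol would be masked first. Aldehyde 23 would be silylated (TBSOTf, 2,6-lutidine) to 2-[(tert-butyldimethylsilyl)oxy]-4-methoxy-6-(methoxymethoxy)-3-[(2R)-5-methyl-2-(prop-1-en-2-yl)hex-4-en-1-yl]benzaldehyde F6. Addition of acetylide 24 would give 3-[2,5-bis(methoxymethoxy)phenyl]-1-{2-[(tert-butyldimethylsilyl)oxy]-4-methoxy-6-(methoxymethoxy)-3-[(2R)-5-methyl-2-(prop-1-en-2-yl)hex-4-en-1-yl]phenyl}prop-2-yn-1-ol F7, which cannot form a quinone methide. Oxidation with MnO2 would give 3-[2,5-bis(methoxymethoxy)phenyl]-1-{2-[(tert-butyldimethylsilyl)oxy]-4-methoxy-6-(methoxymethoxy)-3-[(2R)-5-methyl-2-(prop-1-en-2-yl)hex-4-en-1-yl]phenyl}prop-2-yn-1-one F8. Desilylation with Bu4NF buffered with AcOH would return ynone 26.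

**Step 21.**
- What may go wrong: protonation of the isopropenyl or prenyl alkene, with addition of methanol or cation cyclisation; partial epimerisation of C2 through ring opening once the 5- and 2'-hydroxyls are free; air oxidation of the hydroquinone.
- Fallback: Brønsted acid solvolysis would be replaced by trans-silylation. Treatment of 30 with TMSOTf and 2,2'-bipyridyl in CH2Cl2 at 0 °C converts aryl methoxymethyl ethers, through bipyridinium salts and without free acid, into aryl trimethylsilyl ethers. This would give (2S)-7-methoxy-8-[(2R)-5-methyl-2-(prop-1-en-2-yl)hex-4-en-1-yl]-5-[(trimethylsilyl)oxy]-2-{2,5-bis[(trimethylsilyl)oxy]phenyl}-2,3-dihydro-4H-chromen-4-one F9, whose silyl groups fall off on addition of water at neutral pH to give 31.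

## Further compounds

F1 | step 10 | (4S)-4-benzyl-3-(5-methylhex-4-enoyl)-1,3-oxazolidin-2-one | CC(C)=CCCC(=O)N1[C@@H](Cc2ccccc2)COC1=O
F2 | step 10 | (4S)-4-benzyl-3-[(2R)-2-({2-[(tert-butyldimethylsilyl)oxy]-6-methoxy-4-(methoxymethoxy)phenyl}methyl)-5-methylhex-4-enoyl]-1,3-oxazolidin-2-one | CC(C)=CC[C@H](Cc1c(OC)cc(OCOC)cc1O[Si](C)(C)C(C)(C)C)C(=O)N1[C@@H](Cc2ccccc2)COC1=O
F3 | step 20 | (2RS)-2-[2,5-bis(methoxymethoxy)phenyl]-7-methoxy-5-(methoxymethoxy)-8-[(2R)-5-methyl-2-(prop-1-en-2-yl)hex-4-en-1-yl]-2,3-dihydro-4H-chromen-4-one (mixture of C2 epimers) | C=C(C)[C@H](CC=C(C)C)Cc1c(OC)cc(OCOC)c2c1OC(c1cc(OCOC)ccc1OCOC)CC2=O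
F4 | step 20 | (2R,4R)-2-[2,5-bis(methoxymethoxy)phenyl]-7-methoxy-5-(methoxymethoxy)-8-[(2R)-5-methyl-2-(prop-1-en-2-yl)hex-4-en-1-yl]-3,4-dihydro-2H-chromen-4-ol | C=C(C)[C@H](CC=C(C)C)Cc1c(OC)cc(OCOC)c2c1O[C@@H](c1cc(OCOC)ccc1OCOC)C[C@H]2O
F5 | step 7 | {2-[(tert-butyldimethylsilyl)oxy]-6-methoxy-4-(methoxymethoxy)phenyl}methyl acetate | CC(=O)OCc1c(OC)cc(OCOC)cc1O[Si](C)(C)C(C)(C)C
F6 | step 17 | 2-[(tert-butyldimethylsilyl)oxy]-4-methoxy-6-(methoxymethoxy)-3-[(2R)-5-methyl-2-(prop-1-en-2-yl)hex-4-en-1-yl]benzaldehyde | C=C(C)[C@H](CC=C(C)C)Cc1c(OC)cc(OCOC)c(C=O)c1O[Si](C)(C)C(C)(C)C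
F7 | step 17 | 3-[2,5-bis(methoxymethoxy)phenyl]-1-{2-[(tert-butyldimethylsilyl)oxy]-4-methoxy-6-(methoxymethoxy)-3-[(2R)-5-methyl-2-(prop-1-en-2-yl)hex-4-en-1-yl]phenyl}prop-2-yn-1-ol | C=C(C)[C@H](CC=C(C)C)Cc1c(OC)cc(OCOC)c(C(O)C#Cc2cc(OCOC)ccc2OCOC)c1O[Si](C)(C)C(C)(C)C
F8 | step 17 | 3-[2,5-bis(methoxymethoxy)phenyl]-1-{2-[(tert-butyldimethylsilyl)oxy]-4-methoxy-6-(methoxymethoxy)-3-[(2R)-5-methyl-2-(prop-1-en-2-yl)hex-4-en-1-yl]phenyl}prop-2-yn-1-one | C=C(C)[C@H](CC=C(C)C)Cc1c(OC)cc(OCOC)c(C(=O)C#Cc2cc(OCOC)ccc2OCOC)c1O[Si](C)(C)C(C)(C)C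
F9 | step 21 | (2S)-7-methoxy-8-[(2R)-5-methyl-2-(prop-1-en-2-yl)hex-4-en-1-yl]-5-[(trimethylsilyl)oxy]-2-{2,5-bis[(trimethylsilyl)oxy]phenyl}-2,3-dihydro-4H-chromen-4-one | C=C(C)[C@H](CC=C(C)C)Cc1c(OC)cc(O[Si](C)(C)C)c2c1O[C@H](c1cc(O[Si](C)(C)C)ccc1O[Si](C)(C)C)CC2=O
A1 | alternative 1 | (2S)-2-[2,5-bis(methoxymethoxy)phenyl]-5-hydroxy-7-methoxy-8-[(2R)-5-methyl-2-(prop-1-en-2-yl)hex-4-en-1-yl]-2,3-dihydro-4H-chromen-4-one | C=C(C)[C@H](CC=C(C)C)Cc1c(OC)cc(O)c2c1O[C@H](c1cc(OCOC)ccc1OCOC)CC2=O
A2 | alternative 1 | (2S)-2-[2,5-bis(methoxymethoxy)phenyl]-5-bromo-2,3-dihydro-4H-pyran-4-one | O=C1C[C@@H](c2cc(OCOC)ccc2OCOC)OC=C1Br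
A3 | alternative 1 | {[(6R)-1,3-dimethoxy-9-methyl-6-(prop-1-en-2-yl)deca-1,3,8-trien-1-yl]oxy}trimethylsilane (diene geometry not specified) | C=C(C)[C@H](CC=C(C)C)CC=C(OC)C=C(OC)O[Si](C)(C)C
A4 | alternative 2 | 3-methoxy-5-(methoxymethoxy)-2-[(2R)-5-methyl-2-(prop-1-en-2-yl)hex-4-en-1-yl]phenol (identical with 22) | C=C(C)[C@H](CC=C(C)C)Cc1c(OC)cc(OCOC)cc1O
A5 | alternative 2 | 3-(methoxymethoxy)cyclobut-2-en-1-one | O=C1C=C(OCOC)C1
A6 | alternative 2 | (4R)-1-methoxy-7-methyl-4-(prop-1-en-2-yl)oct-6-en-1-yne | C=C(C)[C@H](CC=C(C)C)CC#COC
A7 | alternative 3 | (2S)-5-[(tert-butyldimethylsilyl)oxy]-2-{2,5-bis[(tert-butyldimethylsilyl)oxy]phenyl}-7-methoxy-8-[(2R)-5-methyl-2-(prop-1-en-2-yl)hex-4-en-1-yl]-2,3-dihydro-4H-chromen-4-one | C=C(C)[C@H](CC=C(C)C)Cc1c(OC)cc(O[Si](C)(C)C(C)(C)C)c2c1O[C@H](c1cc(O[Si](C)(C)C(C)(C)C)ccc1O[Si](C)(C)C(C)(C)C)CC2=O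
A8 | alternative 3 | 1-{2-({2,5-bis[(tert-butyldimethylsilyl)oxy]phenyl}methoxy)-6-[(tert-butyldimethylsilyl)oxy]-4-methoxy-3-[(2R)-5-methyl-2-(prop-1-en-2-yl)hex-4-en-1-yl]phenyl}-2-diazoethan-1-one | C=C(C)[C@H](CC=C(C)C)Cc1c(OC)cc(O[Si](C)(C)C(C)(C)C)c(C(=O)C=[N+]=[N-])c1OCc1cc(O[Si](C)(C)C(C)(C)C)ccc1O[Si](C)(C)C(C)(C)C
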